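The 3,4-dihydro-2H-pyran is disconnected by a retro-oxa-Diels–Alder reaction into (+)-alantolactone and a cis-fused eudesmane enal. The key step exploits the enol ether O–CH=C of the dihydropyran and its spiro carbon C-11, shared with the γ-lactone. The 1-oxadiene O=C12′–C11′=C13′ of the enal adds to the exocyclic C11=C13 methylene of alantolactone, forming O–C11, C13′–C13, the last ring and the spiro stereocentre in one biomimetic operation. The precursor pair is commercial alantolactone and the (5S,7S,10S)-enal, built from (R)-carvone by a conjugate addition/cycloalkylation (methylenecyclohexane annulation) that sets the cis ring fusion.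

Key step: step 10

Remark: eudesmane locants are used for both halves (primed for the enal-derived half). The target SMILES encodes a cis-fused upper decalin with H-5′, the C-7′ substituent and CH3-10′ mutually cis (5′S,7′S,10′S), and a lower half identical with natural (+)-alantolactone; the route is built for exactly this stereostructure.

Step 1
Reactants: 1 5-chloropent-1-yne
Product: 3 2-bromo-5-chloropent-1-ene, via alkenylborane 2 (not isolated)
Conditions: B-Br-9-BBN, CH2Cl2, 0 °C to rt; then AcOH, 0 °C to rt
Reagents that add atoms: B-bromo-9-borabicyclo[3.3.1]nonane, BrB1C2CCCC1CCC2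
Why: Markovnikov syn-bromoboration of the terminal alkyne followed by protodeboronation with acetic acid (haloboration–protonolysis) should give the 2-bromo-1-alkene, the primary chloride being inert.

Step 2
Reactants: 4 (R)-(−)-carvone
Product: 5 (5R)-5-(3-chloroprop-1-en-2-yl)-2-methylcyclohex-2-en-1-one (10-chlorocarvone)
Conditions: Ca(OCl)2, CO2 (dry ice), CH2Cl2/H2O, 0 °C
Reagents that add atoms: calcium hypochlorite, [Ca+2].[O-]Cl.[O-]Cl
Why: ene-type allylic chlorination by HOCl formed in situ should attack only the electron-rich isopropenyl group with double-bond shift, leaving the deactivated enone alkene and the C-5 stereocentre untouched.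

Step 3
Reactants: 5 10-chlorocarvone
Product: 6 (5R)-5-[3-(4-methoxyphenoxy)prop-1-en-2-yl]-2-methylcyclohex-2-en-1-one
Conditions: 4-MeOC6H4OH, K2CO3, cat. KI, MeCN, 60 °C
Reagents that add atoms: 4-methoxyphenol, COc1ccc(O)cc1
Why: Williamson ether synthesis on the allylic chloride (SN2 and SN2′ give the same product) installs a p-methoxyphenyl ether that should survive cuprate, alkoxide and borane conditions and be removable oxidatively.

Step 4
Reactants: 3 2-bromo-5-chloropent-1-ene; 6 aryloxy enone
Product: 9 (3R,5R)-3-(5-chloropent-1-en-2-yl)-5-[3-(4-methoxyphenoxy)prop-1-en-2-yl]-2-methylcyclohexan-1-one (C-2 epimers), via vinyllithium 7 (not isolated), via lithium enolate 8 (not isolated)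
Conditions: 3, t-BuLi (2 equiv), Et2O, −78 °C; PhSCu, THF, −78 to −20 °C; then 6, −78 to −20 °C; aq. NH4Cl
Reagents that add atoms: none
Why: Br–Li exchange and transmetalation give a mixed phenylthio(alkenyl)cuprate whose conjugate addition to the cyclohexenone should occur by axial attack anti to the pseudoequatorial C-5 side chain, setting C-3 trans to it, while C-2 is protonated unselectively and is corrected in step 5.

Step 5
Reactants: 9 chloro ketone
Product: 11 (3R,4aS,8aR)-3-[3-(4-methoxyphenoxy)prop-1-en-2-yl]-8a-methyl-5-methylideneoctahydronaphthalen-1(2H)-one, via potassium enolate 10 (not isolated)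
Conditions: t-BuOK, t-BuOH/THF, 0 °C to rt
Reagents that add atoms: none
Why: intramolecular enolate C-alkylation (6-exo-tet, second stage of the methylenecyclohexane annulation) should proceed through the equilibrating tetrasubstituted enolate, the only one able to reach the chloride through a six-membered transition state, and the pseudoaxial C-3 tether can bond to the adjacent enolate carbon only on its own face, so the quaternary centre forms with the angular methyl cis to the ring-fusion hydrogen.

Step 6
Reactants: 11 bicyclic ketone
Product: 12 (E)-tosylhydrazone of 11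
Conditions: TsNHNH2, cat. AcOH, EtOH, 70 °C
Reagents that add atoms: 4-methylbenzenesulfonohydrazide, Cc1ccc(cc1)S(=O)(=O)NN
Why: acid-catalysed hydrazone condensation at the only carbonyl group should give the tosylhydrazone with the sulfonamide anti to the quaternary carbon.

Step 7
Reactants: 12 tosylhydrazone
Product: 15 (2S,4aS,8aS)-2-[3-(4-methoxyphenoxy)prop-1-en-2-yl]-4a-methyl-8-methylidenedecahydronaphthalene, via N-borylhydrazide 13 (not isolated), via alkyldiazene 14 (not isolated)
Conditions: catecholborane, CHCl3, 0 °C to rt; then NaOAc·3H2O, reflux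
Reagents that add atoms: none
Why: the catecholborane variant of the Caglioti tosylhydrazone reduction (hydroboration of C=N, acetate-induced loss of sulfinate and boron to the alkyldiazene, extrusion of N2) should give the methylene group under near-neutral conditions that leave both 1,1-disubstituted alkenes, the aryl ether and all stereocentres untouched.

Step 8
Reactants: 15 aryl ether
Product: 16 2-[(2S,4aS,8aS)-4a-methyl-8-methylidenedecahydronaphthalen-2-yl]prop-2-en-1-ol
Conditions: CAN, MeCN/H2O (4:1), 0 °C
Reagents that add atoms: none
Why: oxidative dearylation of the p-methoxyphenyl ether (single-electron oxidation of the electron-rich arene and hydrolysis to benzoquinone) should release the primary allylic alcohol without touching the isolated alkenes.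

Step 9
Reactants: 16 allylic alcohol
Product: 17 2-[(2S,4aS,8aS)-4a-methyl-8-methylidenedecahydronaphthalen-2-yl]prop-2-enal
Conditions: activated MnO2, CH2Cl2, rt
Reagents that add atoms: none
Why: chemoselective allylic oxidation with MnO2 should give the 2-substituted acrolein without over-oxidation or alkene migration; the enal is used at once to limit self-dimerisation.

Step 10
Reactants: 17 cis-fused eudesmane enal; 18 (+)-alantolactone
Product: 19 target spiro-dihydropyran
Conditions: 18 (4 equiv), BHT (cat.), PhMe (concentrated), 140 °C, sealed tube, 17 added slowly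
Reagents that add atoms: none
Why: Thermal inverse-demand oxa-Diels–Alder reaction: the s-cis 1-oxadiene of 17 and the C11=C13 alkene of 18 should combine through a concerted, highly asynchronous transition state in which the C13′–C13 bond between the two unsubstituted methylene termini leads and the O–C11 bond follows, which places the oxygen on the carbonyl-bearing carbon. The closest known reactions are the thermal dimerisation of methacrolein, the addition of acrolein to methyl methacrylate and the hetero-Diels–Alder dimerisations of α-methylene carbonyl sesquiterpenoids. The dihydropyran is closed by intermolecular [4π+2π] cycloaddition, both σ-bonds forming suprafacially on one face of the lactone alkene. The only new stereocentre, spiro C-11 (R), is controlled by the cis-fused lactone of 18: the oxadiene should approach the convex face (that of H-7 and H-8), away from the carbocycle, so the pyran oxygen ends up cis to H-7. The step needs cross- over homo-cycloaddition of 17 (its own C11′=C13′ bond is a competing dienophile), which an excess of recoverable 18 and slow addition of 17 should secure, and the unactivated C4′=C15′ and C5=C6 alkenes should be inert at this temperature.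

Compound list
1 | 5-chloropent-1-yne | C#CCCCCl | starting material
2 | (Z)-9-(2-bromo-5-chloropent-1-en-1-yl)-9-borabicyclo[3.3.1]nonane (not isolated) | Br/C(CCCCl)=C\B1C2CCCC1CCC2 | intermediate
3 | 2-bromo-5-chloropent-1-ene | C=C(Br)CCCCl | intermediate
4 | (R)-(−)-carvone, (5R)-2-methyl-5-(prop-1-en-2-yl)cyclohex-2-en-1-one | CC1=CC[C@H](CC1=O)C(C)=C | starting material
5 | (5R)-5-(3-chloroprop-1-en-2-yl)-2-methylcyclohex-2-en-1-one | CC1=CC[C@H](CC1=O)C(=C)CCl | intermediate
6 | (5R)-5-[3-(4-methoxyphenoxy)prop-1-en-2-yl]-2-methylcyclohex-2-en-1-one | CC1=CC[C@H](CC1=O)C(=C)COc1ccc(OC)cc1 | intermediate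
7 | 5-chloro-2-lithiopent-1-ene (not isolated) | [Li]C(=C)CCCCl | intermediate
8 | lithium enolate (C1=C2) of ketone 9, 3,5-trans (not isolated) | C=C(CCCCl)[C@@H]1C[C@@H](C(=C)COc2ccc(OC)cc2)CC(O[Li])=C1C | intermediate
9 | (3R,5R)-3-(5-chloropent-1-en-2-yl)-5-[3-(4-methoxyphenoxy)prop-1-en-2-yl]-2-methylcyclohexan-1-one, mixture of C-2 epimers | ClCCCC(=C)[C@@H]1C[C@@H](C(=C)COc2ccc(OC)cc2)CC(=O)C1C | intermediate
10 | potassium enolate (C1=C2) of ketone 9 (not isolated) | C=C(CCCCl)[C@@H]1C[C@@H](C(=C)COc2ccc(OC)cc2)CC(O[K])=C1C | intermediate
11 | (3R,4aS,8aR)-3-[3-(4-methoxyphenoxy)prop-1-en-2-yl]-8a-methyl-5-methylideneoctahydronaphthalen-1(2H)-one; cis-fused, with 8a-CH3, H-4a and the C-3 side chain on one face | C=C1CCC[C@@]2(C)C(=O)C[C@H](C(=C)COc3ccc(OC)cc3)C[C@@H]12 | intermediate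
12 | (E)-4-methylbenzenesulfonohydrazone of ketone 11 | C=C1CCC[C@@]2(C)/C(=N/NS(=O)(=O)c3ccc(C)cc3)C[C@H](C(=C)COc3ccc(OC)cc3)C[C@@H]12 | intermediate
13 | N-(1,3,2-benzodioxaborol-2-yl)-N-alkyl-N′-tosylhydrazine from hydroboration of 12, either epimer at the new CH (not isolated) | C=C1CCC[C@@]2(C)C(N(NS(=O)(=O)c3ccc(C)cc3)B3Oc4ccccc4O3)C[C@H](C(=C)COc3ccc(OC)cc3)C[C@@H]12 | intermediate
14 | monoalkyl diazene from 13, either epimer at CH–N (not isolated) | C=C1CCC[C@@]2(C)C(N=N)C[C@H](C(=C)COc3ccc(OC)cc3)C[C@@H]12 | intermediate
15 | (2S,4aS,8aS)-2-[3-(4-methoxyphenoxy)prop-1-en-2-yl]-4a-methyl-8-methylidenedecahydronaphthalene | C=C1CCC[C@@]2(C)CC[C@H](C(=C)COc3ccc(OC)cc3)C[C@@H]12 | intermediate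
16 | 2-[(2S,4aS,8aS)-4a-methyl-8-methylidenedecahydronaphthalen-2-yl]prop-2-en-1-ol (cis-fused costol stereoisomer) | C=C1CCC[C@@]2(C)CC[C@H](C(=C)CO)C[C@@H]12 | intermediate
17 | 2-[(2S,4aS,8aS)-4a-methyl-8-methylidenedecahydronaphthalen-2-yl]prop-2-enal (cis-fused costal stereoisomer, 5S,7S,10S in eudesmane numbering) | C=C1CCC[C@@]2(C)CC[C@H](C(=C)C=O)C[C@@H]12 | intermediate
18 | (+)-alantolactone, (3aR,5S,8aR,9aR)-5,8a-dimethyl-3-methylidene-3a,5,6,7,8,8a,9,9a-octahydronaphtho[2,3-b]furan-2(3H)-one | C=C1C(=O)O[C@@H]2C[C@@]3(C)CCC[C@H](C)C3=C[C@H]12 | starting material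
19 | target: 3,4-dihydro-2H-pyran whose C-2 is the spiro carbon C-11 (R) of the alantolactone skeleton (pyran O cis to H-7) and whose C-5 carries the (2S,4aS,8aS)-4a-methyl-8-methylidenedecahydronaphthalen-2-yl group | C=C1CCC[C@@]2(C)CC[C@H](C3=CO[C@@]4(CC3)C(=O)O[C@@H]3C[C@@]5(C)CCC[C@H](C)C5=C[C@@H]34)C[C@@H]12 | target

Total step count: 10
Longest linear sequence: 9 steps (steps 2 to 10, from (R)-carvone); step 1 prepares the annulation reagent.

Steps most likely to fail

Step 10 (oxa-Diels–Alder). Self-cycloaddition of 17 through its own C11′=C13′ bond, or a sluggish reaction between two electron-poor partners, may outrun the cross-cycloaddition, and facial discrimination on the lactone may be incomplete. The fallback sets out from 18 and comes back to the route at 19. It assembles the same ring stepwise with matched polarity, so the dihydropyran is still the last ring closed. Nucleophilic (Weitz–Scheffer) epoxidation of 18 with t-BuOOH/DBU should occur on the convex face and give the 11,13-epoxide of alantolactone F1, which fixes the C-11 oxygen configuration. Opening at the primary C-13 with LiI/AcOH should give the iodohydrin 11-hydroxy-13-iodo-11,13-dihydroalantolactone F2. Giese addition of its nucleophilic C-13 radical to the electron-poor enal 17 (Bu3SnH, AIBN, PhH, 80 °C) should give the δ-hydroxy aldehyde F3, which should close to the lactol F4. Dehydration of the lactol (MsCl, Et3N) then gives 19.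

Step 4 (cuprate addition). The ω-chloro alkenyllithium may decompose before transmetalation, or the α-methyl enone may enolise or add the hindered alkenyl group only slowly. The fallback sets out from 6 (with 3) and comes back at 9. Nickel-catalysed reductive conjugate addition of the alkenyl bromide 3 to enone 6 (NiCl2·glyme, neocuproine, Mn, Et3SiCl, DMF) avoids organolithium species, tolerates the alkyl chloride and should give the triethylsilyl enol ether of the chloro ketone F5 with the same anti approach. Mild acid hydrolysis returns 9.

Step 6 (tosylhydrazone formation, together with its reduction in step 7). Condensation at the neopentyl C-9 carbonyl may stall, or hydride delivery to the hindered hydrazone may be slow. The fallback sets out from 11 and comes back at 15 by radical deoxygenation. NaBH4 reduction should give the secondary alcohol F6, and NaH/CS2/MeI its S-methyl xanthate F7. Barton–McCombie reduction (Bu3SnH, AIBN, PhMe, 110 °C) then gives 15. The C-9 radical has only 4-exo or 5-endo modes of addition to the two alkenes and should be reduced without cyclisation.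

Further compounds
F1 | step 10 | 11,13-epoxide of alantolactone, epoxide oxygen on the convex face (cis to H-7) | O1C[C@@]12C(=O)O[C@@H]3C[C@@]4(C)CCC[C@H](C)C4=C[C@H]23
F2 | step 10 | 11-hydroxy-13-iodo-11,13-dihydroalantolactone, hydroxyl cis to H-7 | O[C@@]1(CI)C(=O)O[C@@H]2C[C@@]3(C)CCC[C@H](C)C3=C[C@H]12
F3 | step 10 | δ-hydroxy aldehyde from Giese addition of F2 to 17, epimers at the formyl-bearing carbon | C=C1CCC[C@@]2(C)CC[C@H](C(C=O)CC[C@]3(O)C(=O)O[C@@H]4C[C@@]5(C)CCC[C@H](C)C5=C[C@H]34)C[C@@H]12
F4 | step 10 | spiro lactol (2-hydroxytetrahydropyran) formed by ring closure of F3, epimers at the anomeric and adjacent carbons | C=C1CCC[C@@]2(C)CC[C@H](C3C(O)O[C@@]4(CC3)C(=O)O[C@@H]3C[C@@]5(C)CCC[C@H](C)C5=C[C@@H]34)C[C@@H]12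
F5 | step 4 | triethylsilyl enol ether (C1=C2) of chloro ketone 9 | C=C(CCCCl)[C@@H]1C[C@@H](C(=C)COc2ccc(OC)cc2)CC(O[Si](CC)(CC)CC)=C1C
F6 | step 6 | secondary alcohol from reduction of ketone 11, either carbinol epimer | C=C1CCC[C@@]2(C)C(O)C[C@H](C(=C)COc3ccc(OC)cc3)C[C@@H]12
F7 | step 6 | O-alkyl S-methyl xanthate of F6 | C=C1CCC[C@@]2(C)C(OC(=S)SC)C[C@H](C(=C)COc3ccc(OC)cc3)C[C@@H]12
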